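**Plan**

- Retrosynthesis: the butanoate C–O bond is cut first. Ring B of the naphthazarin (C5–C8) is then cut at C4a–C5 and C8–C8a into furan and a 3,6-dimethoxybenzyne. The side chain is cut at C3'=C4' (metathesis) and C1'–C2' (allylation), which leads back to 4-bromo-2,5-dimethoxybenzaldehyde.
- Enabling feature: in the 5,8-dihydroxy-1,4-naphthoquinone core the C1/C4 carbonyls and the C5/C8 hydroxyls exchange roles by tautomerism. Substituted ring A (C1–C4, C4a, C8a) can therefore be carried as a 1,4-dimethoxybenzene, while unsubstituted ring B, with para oxygens on C5 and C8, is made last from the four carbons and the oxygen of furan.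
- Forward: side chain on the bromoarene (steps 1–3), ring B by aryne–furan [4+2] cycloaddition (step 4), silyl-to-butanoyl exchange (steps 5 and 6), bridge opening and oxidation to one quinone in a single flask (step 7), oxidative demethylation and reduction to the naphthazarin (step 8).
- Stereochemistry: the only stereocentre, C1' (R), is set in step 1 by a chiral phosphoric acid-catalysed allylboration; no later step breaks a bond at C1'.

Key step: step 4

Assumption: the two naphthazarin tautomers (side chain on the quinone ring or on the hydroquinone ring) interconvert freely, so 19 is a single compound. The bridgehead centres of 11, 12 and 14 are left undefined in the SMILES because both diastereomers form and are carried on together. The regioisomeric naphthols 15 and 16 arise side by side in step 7 and are oxidised in the same flask to the one quinone 17.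

**Route**

Step 1
Reactants: 1 4-bromo-2,5-dimethoxybenzaldehyde; 2 allylboronic acid pinacol ester
Product: 4 (1R)-1-(4-bromo-2,5-dimethoxyphenyl)but-3-en-1-ol, via pinacol borate ester 3 (not isolated)
Conditions: (R)-3,3'-bis(2,4,6-triisopropylphenyl)-1,1'-binaphthyl-2,2'-diyl hydrogen phosphate (5 mol%), toluene, −30 °C; aq. NaHCO3 work-up
Reagents that add atoms: none
Why: Chiral phosphoric acid-catalysed allylboration of an aryl aldehyde: the acid is expected to bind the boronate oxygen and the formyl hydrogen in a closed chair transition state, and the (R)-catalyst should direct the allyl group to the re face of the aldehyde, which sets C1' as R (to be confirmed by chiral HPLC); the aryl bromide and the methoxy groups do not interfere.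

Step 2
Reactants: 4 (1R)-1-(4-bromo-2,5-dimethoxyphenyl)but-3-en-1-ol
Product: 5 {[(1R)-1-(4-bromo-2,5-dimethoxyphenyl)but-3-en-1-yl]oxy}(tert-butyl)dimethylsilane
Conditions: t-BuMe2SiCl, imidazole, DMF, rt
Reagents that add atoms: tert-butyldimethylsilyl chloride, CC(C)(C)[Si](C)(C)Cl
Why: Standard silylation of a secondary alcohol (silyl chloride with imidazole) should mask the hydroxyl as an ether that has no acidic hydrogen and withstands the LiN(iPr)2 of step 4; C1' is not touched.

Step 3
Reactants: 5 {[(1R)-1-(4-bromo-2,5-dimethoxyphenyl)but-3-en-1-yl]oxy}(tert-butyl)dimethylsilane; 6 2-methylbut-2-ene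
Product: 7 {[(1R)-1-(4-bromo-2,5-dimethoxyphenyl)-4-methylpent-3-en-1-yl]oxy}(tert-butyl)dimethylsilane
Conditions: second-generation Grubbs catalyst RuCl2(=CHPh)(PCy3)(H2IMes) (H2IMes = 1,3-dimesitylimidazolidin-2-ylidene; 3 mol%), 2-methylbut-2-ene (large excess), CH2Cl2, rt
Reagents that add atoms: none
Why: Olefin cross-metathesis of a terminal alkene with 2-methylbut-2-ene in large excess should transfer an isopropylidene unit and release propene, giving the prenyl terminus; the trisubstituted product is a poor metathesis substrate, and the aryl bromide and silyl ether are inert to the catalyst.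

Step 4
Reactants: 7 {[(1R)-1-(4-bromo-2,5-dimethoxyphenyl)-4-methylpent-3-en-1-yl]oxy}(tert-butyl)dimethylsilane; 8 furan
Product: 11 tert-butyl{[(1R)-1-(5,8-dimethoxy-1,4-dihydro-1,4-epoxynaphthalen-6-yl)-4-methylpent-3-en-1-yl]oxy}dimethylsilane (both bridgehead diastereomers), via ortho-bromoaryllithium 9 (not isolated), via aryne 10 (not isolated)
Conditions: LiN(iPr)2 (2 equiv), furan (15 equiv), THF, −78 °C → rt
Reagents that add atoms: none
Why: LiN(iPr)2 should remove the ring hydrogen at C3 of the bromoarene, the position flanked by bromine and methoxy and so the most acidic C–H in the molecule, and the ortho-bromoaryllithium 9 should lose LiBr on warming to give the 4-substituted 3,6-dimethoxybenzyne 10. The aryne is trapped by excess furan in a concerted, suprafacial [4+2] cycloaddition (aryne Diels–Alder reaction), the direct analogue of the known reaction of 2-bromo-1,4-dimethoxybenzene with LiN(iPr)2 and furan. The new six-membered carbocycle (ring B) is closed by an intermolecular [4+2] annulation in which the two aryne carbons bond to C2 and C5 of furan, forming the C4a–C5 and C8–C8a bonds of the target in one event. The two bridgehead stereocentres are necessarily cis across the oxygen bridge, but their sense relative to remote C1' is not controlled, which is harmless because both are destroyed when the bridge is opened in step 7. The step needs deprotonation at the aryl C3–H and not at the benzylic C1'–H or at C6–H; this is secured by the combined acidifying effect of bromine and methoxy and by the low kinetic acidity of a benzylic silyl ether C–H toward LiN(iPr)2 at −78 °C, while lithiation at C6 would be reversible and unproductive. Furan is symmetric, so no regiochemical question arises, and its large excess should outcompete addition of the amide or the amine to the aryne; the silyl ether and the trisubstituted alkene are not attacked by the base at these temperatures.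

Step 5
Reactants: 11 tert-butyl{[(1R)-1-(5,8-dimethoxy-1,4-dihydro-1,4-epoxynaphthalen-6-yl)-4-methylpent-3-en-1-yl]oxy}dimethylsilane
Product: 12 (1R)-1-(5,8-dimethoxy-1,4-dihydro-1,4-epoxynaphthalen-6-yl)-4-methylpent-3-en-1-ol
Conditions: n-Bu4NF, THF, 0 °C → rt
Reagents that add atoms: none
Why: Fluoride-mediated desilylation, driven by the Si–F bond, should free the alcohol at a stage where nothing in the molecule is sensitive to basic fluoride (no quinone yet); only the O–Si bond is cut, so C1' keeps its configuration.

Step 6
Reactants: 12 (1R)-1-(5,8-dimethoxy-1,4-dihydro-1,4-epoxynaphthalen-6-yl)-4-methylpent-3-en-1-ol; 13 butanoic anhydride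
Product: 14 (1R)-1-(5,8-dimethoxy-1,4-dihydro-1,4-epoxynaphthalen-6-yl)-4-methylpent-3-en-1-yl butanoate
Conditions: (n-PrCO)2O, Et3N, 4-(dimethylamino)pyridine (cat.), CH2Cl2, 0 °C → rt
Reagents that add atoms: none
Why: Nucleophile-catalysed acylation of the secondary benzylic alcohol (acyl transfer through the N-acylpyridinium ion) should install the butanoate of the target, an acid-tolerant group that cannot cyclise onto the alkene, before any acidic or oxidative step; the C1'–O bond is not broken.

Step 7
Reactants: 14 (1R)-1-(5,8-dimethoxy-1,4-dihydro-1,4-epoxynaphthalen-6-yl)-4-methylpent-3-en-1-yl butanoate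
Product: 17 (1R)-1-(1,4-dimethoxy-5,8-dioxo-5,8-dihydronaphthalen-2-yl)-4-methylpent-3-en-1-yl butanoate, via 5-naphthol 15 (not isolated), via 8-naphthol 16 (not isolated)
Conditions: CF3CO2H (3 equiv), CH2Cl2, 0 °C, Ar; then dilute with MeCN–H2O (4:1), PhI(OCOCF3)2 (2.2 equiv), 0 °C
Reagents that add atoms: water, O
Why: Acid-catalysed isomerisation of the 1,4-epoxy-1,4-dihydronaphthalene (protonation of the bridging oxygen, ionisation of either bridgehead C–O bond to an allylic, methoxy-stabilised benzylic cation, 1,2-hydride shift and enolisation) should give the regioisomeric 1-naphthols 15 and 16, and oxidation of the unpurified pair in the same flask with the trivalent iodine reagent PhI(OCOCF3)2 in aqueous acetonitrile (water attacks the free para position of the aryloxy-iodane, a second equivalent oxidises the resulting hydroquinone) should convert both into the same 5,8-dimethoxy-1,4-naphthoquinone, so the air-sensitive naphthols are never handled; the phenols should react far faster than the dimethoxyarene, the trisubstituted alkene or the ester, and the C1'–O bond is not involved.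

Step 8
Reactants: 17 (1R)-1-(1,4-dimethoxy-5,8-dioxo-5,8-dihydronaphthalen-2-yl)-4-methylpent-3-en-1-yl butanoate
Product: 19 butylshikonin [(1R)-1-(5,8-dihydroxy-1,4-dioxo-1,4-dihydronaphthalen-2-yl)-4-methylpent-3-en-1-yl butanoate], via naphthalene-1,4,5,8-tetrone 18 (not isolated)
Conditions: AgO (4 equiv), 6 M HNO3, 1,4-dioxane, rt, 5–10 min; then Na2S2O4 (1.1 equiv), H2O–EtOAc, 0 °C
Reagents that add atoms: water, O
Why: Oxidative demethylation of a para-dimethoxyarene by AgO in nitric acid (arene radical cation, ipso attack of water, loss of methanol) should give the naphthalene-1,4,5,8-tetrone, whose immediate two-electron reduction with a limited amount of Na2S2O4 gives the naphthazarin, drawn as the tautomer with the side chain on the quinone ring; the alkyl group on the dimethoxy ring assists its oxidation and C1' is not involved.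

**Compound list**

1 | 4-bromo-2,5-dimethoxybenzaldehyde | COc1cc(Br)c(OC)cc1C=O | starting material
2 | allylboronic acid pinacol ester (2-allyl-4,4,5,5-tetramethyl-1,3,2-dioxaborolane) | C=CCB1OC(C)(C)C(C)(C)O1 | starting material
3 | 2-{[(1R)-1-(4-bromo-2,5-dimethoxyphenyl)but-3-en-1-yl]oxy}-4,4,5,5-tetramethyl-1,3,2-dioxaborolane | CC1(C)OB(O[C@H](CC=C)c2cc(OC)c(Br)cc2OC)OC1(C)C | intermediate
4 | (1R)-1-(4-bromo-2,5-dimethoxyphenyl)but-3-en-1-ol | O[C@H](CC=C)c1cc(OC)c(Br)cc1OC | intermediate
5 | {[(1R)-1-(4-bromo-2,5-dimethoxyphenyl)but-3-en-1-yl]oxy}(tert-butyl)dimethylsilane | CC(C)(C)[Si](C)(C)O[C@H](CC=C)c1cc(OC)c(Br)cc1OC | intermediate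
6 | 2-methylbut-2-ene | CC=C(C)C | starting material
7 | {[(1R)-1-(4-bromo-2,5-dimethoxyphenyl)-4-methylpent-3-en-1-yl]oxy}(tert-butyl)dimethylsilane | CC(C)(C)[Si](C)(C)O[C@H](CC=C(C)C)c1cc(OC)c(Br)cc1OC | intermediate
8 | furan | c1ccoc1 | starting material
9 | {[(1R)-1-(4-bromo-3-lithio-2,5-dimethoxyphenyl)-4-methylpent-3-en-1-yl]oxy}(tert-butyl)dimethylsilane | CC(C)(C)[Si](C)(C)O[C@H](CC=C(C)C)c1cc(OC)c(Br)c([Li])c1OC | intermediate
10 | 3,6-dimethoxybenzyne bearing the (1R)-1-(tert-butyldimethylsilyloxy)-4-methylpent-3-enyl group at C4 | CC(C)(C)[Si](C)(C)O[C@H](CC=C(C)C)C1=C(OC)C#CC(OC)=C1 | intermediate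
11 | tert-butyl{[(1R)-1-(5,8-dimethoxy-1,4-dihydro-1,4-epoxynaphthalen-6-yl)-4-methylpent-3-en-1-yl]oxy}dimethylsilane (both bridgehead diastereomers) | CC(C)(C)[Si](C)(C)O[C@H](CC=C(C)C)c1cc(OC)c2C3C=CC(O3)c2c1OC | intermediate
12 | (1R)-1-(5,8-dimethoxy-1,4-dihydro-1,4-epoxynaphthalen-6-yl)-4-methylpent-3-en-1-ol (both bridgehead diastereomers) | O[C@H](CC=C(C)C)c1cc(OC)c2C3C=CC(O3)c2c1OC | intermediate
13 | butanoic anhydride | CCCC(=O)OC(=O)CCC | starting material
14 | (1R)-1-(5,8-dimethoxy-1,4-dihydro-1,4-epoxynaphthalen-6-yl)-4-methylpent-3-en-1-yl butanoate (both bridgehead diastereomers) | CCCC(=O)O[C@H](CC=C(C)C)c1cc(OC)c2C3C=CC(O3)c2c1OC | intermediate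
15 | (1R)-1-(5-hydroxy-1,4-dimethoxynaphthalen-2-yl)-4-methylpent-3-en-1-yl butanoate | CCCC(=O)O[C@H](CC=C(C)C)c1cc(OC)c2c(O)cccc2c1OC | intermediate
16 | (1R)-1-(8-hydroxy-1,4-dimethoxynaphthalen-2-yl)-4-methylpent-3-en-1-yl butanoate | CCCC(=O)O[C@H](CC=C(C)C)c1cc(OC)c2cccc(O)c2c1OC | intermediate
17 | (1R)-1-(1,4-dimethoxy-5,8-dioxo-5,8-dihydronaphthalen-2-yl)-4-methylpent-3-en-1-yl butanoate | CCCC(=O)O[C@H](CC=C(C)C)c1cc(OC)c2C(=O)C=CC(=O)c2c1OC | intermediate
18 | (1R)-4-methyl-1-(1,4,5,8-tetraoxo-1,4,5,8-tetrahydronaphthalen-2-yl)pent-3-en-1-yl butanoate | CCCC(=O)O[C@H](CC=C(C)C)C1=CC(=O)C2=C(C1=O)C(=O)C=CC2=O | intermediate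
19 | butylshikonin, (1R)-1-(5,8-dihydroxy-1,4-dioxo-1,4-dihydronaphthalen-2-yl)-4-methylpent-3-en-1-yl butanoate | CCCC(=O)O[C@H](CC=C(C)C)C1=CC(=O)c2c(O)ccc(O)c2C1=O | target

**Step count**

Total: 8 steps. Longest linear sequence: 8 steps, from 1 to 19.

**Steps most likely to fail**

Step 8. The risks are oxidation of the trisubstituted alkene or the benzylic position by divalent silver in nitric acid, hydration of the very electrophilic tetrone before it is reduced, and over-reduction followed by reductive loss of the butanoate. The fallback replaces the redox sequence by a non-oxidative, chelation-assisted ether cleavage. It sets out from 17, in which each methoxy group lies peri to a quinone carbonyl. BCl3 in CH2Cl2 at −78 °C should bind carbonyl and ether oxygen together and deliver chloride to the O-methyl carbon, a known mode of cleavage for methoxy groups next to a carbonyl. Mild aqueous hydrolysis of the boron chelates then returns to the route at 19; no new compound is made on the way (none, F0).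

Step 7. The risks are acid-induced ionisation of the benzylic C1'–O bond (loss of configuration or elimination), protonation of the trisubstituted alkene, and carry-over of acid-derived side products into the oxidation. The fallback drops the Brønsted acid for a neutral, metal-mediated cleavage of the strained allylic C–O bond. It sets out from 14, which is heated with catalytic [RuCl2(CO)3]2 in ClCH2CH2Cl at 60 °C, a known isomerisation of 7-oxabenzonorbornadienes to 1-naphthols. The naphthols 15 and 16 so formed are passed through a short silica plug under argon and oxidised with PhI(OCOCF3)2 in MeCN–H2O at 0 °C as in the route, which is rejoined at 17; no new compound is made on the way (none, F0).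

Step 4. The risks are capture of the aryne by the amide or by diisopropylamine instead of furan, incomplete loss of LiBr at temperatures the substrate tolerates, and competing lithiation elsewhere. The fallback separates metalation from aryne formation and makes the aryne in an amine-free medium. It sets out from 7, which is lithiated with LiN(iPr)2 in THF at −78 °C without furan and quenched with 1,2-diiodoethane. This should give the ortho-bromo-iodoarene {[(1R)-1-(4-bromo-3-iodo-2,5-dimethoxyphenyl)-4-methylpent-3-en-1-yl]oxy}(tert-butyl)dimethylsilane F1, whose structure confirms the site of metalation. Iodine–lithium exchange with n-BuLi in toluene containing excess furan (−78 °C → rt) then regenerates the aryllithium, which loses LiBr; the aryne is trapped as before and the route is rejoined at 11.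

Further compounds
F1 | step 4 | {[(1R)-1-(4-bromo-3-iodo-2,5-dimethoxyphenyl)-4-methylpent-3-en-1-yl]oxy}(tert-butyl)dimethylsilane | CC(C)(C)[Si](C)(C)O[C@H](CC=C(C)C)c1cc(OC)c(Br)c(I)c1OC
F0 | step 7 | none | none
F0 | step 8 | none | none
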